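## Analysis of the target

The target (26) is a dimeric isoflavonoid. Its upper isoflavan (benzo ring A, pyran ring C, ring B = 3-hydroxy-2,4-dimethoxyphenyl on C-3) carries a fourth arene, ring D, on C-4. Ring D is also the 3-aryl group of a lower isoflavan (rings A' and C'), bound to C-3' through D-6. Ring D is numbered D-1 (on C-4), D-2 (OMe), D-3 (H), D-4 (OH), D-5 (H), D-6 (on C-3'). There are three stereocentres: C-3 (R) and C-4 (S) are vicinal and trans, and C-3' (R) lies on the far side of ring D, so it cannot be relayed from the upper pair and must be set on its own. The sensitive features are four free phenols on electron-rich rings, a doubly benzylic C-4 methine para to O-7, and aryloxy groups β to C-3 and C-3' that are expelled whenever a carbanion forms at those carbons. Three methyl ethers must be told apart from four hydroxyls, and on ring D the methyl ether (D-2) and the free hydroxyl (D-4) share one ring. The main difficulty is ring D itself: it is 1,2,3,5-tetrasubstituted, both of its neighbouring carbon substituents are branched, and D-1 is wedged between the D-2 oxygen and D-6, so joining a finished arene to C-4 at that position is adverse in both sterics and regiochemistry. The strategy rests on the fact that the oxygens on D-2 and D-4 are 1,3-related while the carbon substituents sit on D-1 and D-6. Ring D is therefore the aromatised form of a 4,5-disubstituted cyclohexane-1,3-dione, which an acetate ester on C-4 (giving D-1 and D-2) and a methyl enone on C-3' (giving D-3 to D-6) assemble with every atom placed by connectivity.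

## Retrosynthetic reasoning

**26 from 25.** The last disconnection removes protecting groups only. The four phenolic oxygens (O-7, O-7', the ring B hydroxyl and the D-4 oxygen) are carried as benzyl ethers in 25, with all three methoxy groups in place. Benzyl ethers tolerate strong base, Lewis acids at low temperature and homogeneous reduction catalysts, and one hydrogenolysis removes them without touching methyl ethers or stereocentres.

**25 from 23 by way of 24.** The two O–alkyl bonds on ring D are cut, leading to resorcinol 23. The forward order is fixed by sterics: the exposed D-4 hydroxyl is benzylated first (24), and the D-2 hydroxyl, hindered by the neighbouring diarylmethine but by then the only free one, is methylated second. The reverse order would require selective alkylation of the hindered position.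

**23 from 21.** Ring D is taken back to cyclohexane-1,3-dione 21, in which D-1 and D-6 are sp3 methines and D-3 and D-5 are methylenes. Both congested bonds from ring D to the chromans then end at sp3 carbons that enolate chemistry can form, and the two extra stereocentres need no control because aromatisation erases them. The forward step must remove two hydrogens without harming benzyl ethers, alkoxyarenes or the C-4 methine. A palladium-mediated oxidation of the bis(silyl) dienol ether 22 is planned.

**21 from 9 and 18 (key disconnection).** The bonds D-1–D-6 and D-2–D-3 are cut. D-1 and D-2 stay with the upper half as the acetate side chain of ester 9, and D-3 to D-6 stay with the lower half as methyl enone 18. The cut runs between the two chroman units, so each half arrives with its stereocentres complete. The roles cannot be exchanged, because an ester on the lower half and an enone on the upper half would place the oxygens on D-3 and D-5. Forward, the ketene acetal 19 of 9 must add in a conjugate sense to 18 under a Lewis acid to give keto ester 20, and an alkoxide must then close 20 to 21.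

**9 from 7 and 8.** The C-4–CH2 bond is cut. C-4 becomes a cation stabilised by O-1 and O-7, generated from cis-alcohol 7, and the acetate unit is the commercial ketene silyl acetal 8. The ring B substituent on C-3 should direct 8 to the opposite face, giving the trans relationship from a single existing stereocentre.

**7 from 6.** The C-4–H bond is cut. Isoflavanone 6 epimerises easily at C-3, so one asymmetric transfer hydrogenation with dynamic kinetic resolution can set C-3 and C-4 together and 6 can be made racemic.

**6 from 2 and 5; 2 from 1; 5 from 3 by way of 4.** The C-3–ring B bond is cut as a palladium-catalysed α-arylation of chromanone 2 (the benzyl ether of 1) with bromide 5. Bromide 5 comes from 3 by benzylation (4) and a bromination directed by the two methoxy groups.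

**18 from 16 and 17; 17 from 15; 15 from 14.** The enone C=C bond is cut to aldehyde 17 and ylide 16. Aldehyde 17 is epimerisable and prone to β-elimination, so it is generated from alcohol 15 and consumed in the same flask. Alcohol 15 is the reduction product of acid 14.

**14 from 13; 13 from 12; 12 from 10 and 11.** C-3' is set by asymmetric hydrogenation of chromene acid 13, a substrate class for which the carboxyl group directs the catalyst. Acid 13 comes from ester 12, the annulation product of salicylaldehyde 10 and acrylate 11 (bonds O-1'–C-2' and C-3'–C-4').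

## Alternatives that were turned down

**Alternative 1:** Ring D is taken as a finished arene and both carbon substituents are attached in one insertion.
- *Forward key step:* fluoride releases 5-benzyloxy-3-methoxybenzyne from silyl triflate A1. The enolate of β-keto ester A2 adds to the aryne carbon remote from the methoxy group, the resulting aryl anion closes onto the ketone, and the four-membered alkoxide fragments to keto ester A3. This forms D-6–CH2 (future C-3') and D-1–C(=O) (future C-4).
- *For:* the ring D oxygens are differentiated from the start and no dehydrogenation is needed. On these two points it is stronger than the chosen route. The insertion regiochemistry follows the known directing effect of an aryne methoxy group.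
- *Against:* A3 is flat and achiral. C-3 with ring B and C-2 must still be built onto a diaryl ketone flanked by two ortho substituents, with the trans relationship set afterwards. C-3' needs an enantioselective alkylation with a ring A' benzyl unit, reduction and ring closure. A1 itself needs several steps.
- *Comparison:* the key step comes early and leaves all three stereocentres and two pyran rings to a long sequence. The chosen route instead joins two complete, enantioenriched halves and needs only four functional-group steps afterwards.

**Alternative 2:** Lower C-3' is formed with two bonds at once, on the complete upper unit.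
- *Forward key step:* vinyllithium A5 adds to pinacol boronate A4 (boron on D-6). A palladium aryl formed from aryl triflate A6 and a chiral MandyPhos-type ligand triggers a 1,2-shift of ring D from boron to the internal vinyl carbon, and reductive elimination gives the secondary boronic ester A7. This forms C-3'–D-6 and C-4'–C-4a'.
- *For:* C-3' is set under catalyst control at the moment it is bound to ring D, without passing through an epimerisable aldehyde such as 17. On that point it is stronger than the chosen route. The boron atom then serves for C-2' (homologation, oxidation, etherification).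
- *Against:* the migrating aryl group is ortho to the bulky chroman-4-yl substituent on D-1, a situation in which ate-complex formation and migration are both hindered. A4 requires C-4 to be bonded to a preformed arene between a methoxy group and the boron-bearing carbon, which is the very bond the analysis identifies as hardest. About five steps follow the key step.
- *Comparison:* the chosen route avoids coupling any preformed ring D at D-1 and sets the stereocentres early on simple substrates.

**Alternative 3:** The C-3'–C-4' bond is made by annulation of a ring D homophthalic anhydride with a ring A' aldehyde.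
- *Forward key step:* a bifunctional cinchona squaramide enolises anhydride A8 and activates aldehyde A9. The benzylic carbon adds to the aldehyde and the alkoxide acylates on the aryl-bound carbonyl, giving the trans isochromanone acid A10 with a free carboxyl that would become C-2'.
- *For:* one organocatalytic step from achiral partners sets C-3' and forms a skeletal bond, and ring D again carries differentiated oxygens. Both are points in its favour over the chosen route.
- *Against:* the lactone C–O bond at C-4' must later be removed reductively, which collides with benzyl protection. The lactone carbonyl on D-1 is a di-ortho-substituted aryl carboxyl, and the whole upper chroman, with ring A, C-3, ring B and two stereocentres, would have to be raised on it with no control relative to the distant C-3'.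
- *Comparison:* the chosen route brings the upper chroman in complete form and makes ring D from it, so the hindered D-1 position is built, not substituted.

Key step: step 12

Assumption: the absolute sense of the two catalytic reductions (steps 5 and 9) is assigned by analogy with chroman-4-one and with tiglic acid; if either analogy fails, the mirror-image ligand is used and nothing else changes.

Abbreviations in names: ArB = 3-(benzyloxy)-2,4-dimethoxyphenyl (protected ring B). The C-4 descriptor reads S in 9 and 23–26 and R in 19–22, and the lower-chroman C-3 descriptor reads S in 14 and 17 and R in 15, 18 and all later compounds, only because substituent priorities change; the spatial arrangement is the same throughout.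

## Route

Step 1
Reactants: 1 7-hydroxychroman-4-one
Product: 2 7-(benzyloxy)chroman-4-one
Conditions: BnBr, K2CO3, acetone, reflux
Reagents that add atoms: benzyl bromide, BrCc1ccccc1
Why: Williamson etherification of the only phenol; carbonate is too weak a base to open the chromanone by retro-oxa-Michael reaction.

Step 2
Reactants: 3 2,6-dimethoxyphenol
Product: 4 2-(benzyloxy)-1,3-dimethoxybenzene
Conditions: BnBr, K2CO3, DMF, 60 °C
Reagents that add atoms: benzyl bromide, BrCc1ccccc1
Why: Williamson etherification; it masks the future ring B hydroxyl for the whole route.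

Step 3
Reactants: 4 2-(benzyloxy)-1,3-dimethoxybenzene
Product: 5 2-(benzyloxy)-4-bromo-1,3-dimethoxybenzene
Conditions: NBS, MeCN, 0 °C to rt
Reagents that add atoms: N-bromosuccinimide, O=C1CCC(=O)N1Br
Why: Electrophilic aromatic bromination; the two flanking methoxy groups lie in the ring plane and activate C-4 (ortho to one, para to the other), whereas the central benzyloxy group is twisted out of conjugation, as is usual for 1,2,3-trialkoxybenzenes.

Step 4
Reactants: 2 7-(benzyloxy)chroman-4-one; 5 2-(benzyloxy)-4-bromo-1,3-dimethoxybenzene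
Product: 6 rac-7-(benzyloxy)-3-ArB-chroman-4-one
Conditions: Pd(OAc)2 (cat.), P(t-Bu)3·HBF4, NaOtBu, toluene, 80 °C
Reagents that add atoms: none
Why: Palladium-catalysed ketone α-arylation, a known entry to isoflavanones from chroman-4-ones; the product is more acidic than 2 and rests as its enolate, which together with the ortho methoxy group should prevent a second arylation.

Step 5
Reactants: 6 rac-7-(benzyloxy)-3-ArB-chroman-4-one
Product: 7 (3R,4R)-7-(benzyloxy)-3-ArB-chroman-4-ol (3,4-cis)
Conditions: RuCl(p-cymene)[(R,R)-TsDPEN] (cat.), HCO2H/Et3N (5:2), EtOAc, 40 °C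
Reagents that add atoms: none
Why: Asymmetric transfer hydrogenation with dynamic kinetic resolution; C-3 of 6 racemises through the enol in the amine medium and the catalyst should reduce the 3R ketone fastest with hydride arriving on the face away from ring B, so that C-4 (R, catalyst control) and C-3 (R, by resolution) are set together as the cis alcohol.

Step 6
Reactants: 7 (3R,4R)-7-(benzyloxy)-3-ArB-chroman-4-ol; 8 tert-butyl[(1-methoxyethenyl)oxy]dimethylsilane
Product: 9 methyl 2-[(3R,4S)-7-(benzyloxy)-3-ArB-chroman-4-yl]acetate (3,4-trans)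
Conditions: 8 (3 equiv), TMSOTf (0.2 equiv), CH2Cl2, −78 °C
Reagents that add atoms: none
Why: Lewis-acid benzylic substitution (Mukaiyama-type alkylation) through the C-4 cation, which O-1 and O-7 stabilise; 8 should add to the half-chair cation on the face opposite ring B, making C-4 S and trans to the untouched C-3, as in C-4 substitutions of flavan-type 4-ols with silyl nucleophiles.

Step 7
Reactants: 10 4-(benzyloxy)-2-hydroxybenzaldehyde; 11 tert-butyl acrylate
Product: 12 tert-butyl 7-(benzyloxy)-2H-chromene-3-carboxylate
Conditions: DABCO, neat in excess 11, 80 °C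
Reagents that add atoms: none
Why: Baylis–Hillman addition of the acrylate to the aldehyde followed by intramolecular conjugate addition of the phenoxide and loss of water; the bulky tert-butyl ester disfavours the competing lactonisation to a coumarin.

Step 8
Reactants: 12 tert-butyl 7-(benzyloxy)-2H-chromene-3-carboxylate
Product: 13 7-(benzyloxy)-2H-chromene-3-carboxylic acid
Conditions: TFA, CH2Cl2, 0 °C to rt
Reagents that add atoms: none
Why: Acidolysis of the tert-butyl ester through the tert-butyl cation; the aryl benzyl ether and the conjugated chromene should be stable to brief exposure to TFA at room temperature.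

Step 9
Reactants: 13 7-(benzyloxy)-2H-chromene-3-carboxylic acid
Product: 14 (3S)-7-(benzyloxy)chroman-3-carboxylic acid
Conditions: H2 (20 bar), Ru(OAc)2[(R)-H8-BINAP] (cat.), MeOH, rt
Reagents that add atoms: none
Why: Asymmetric hydrogenation of an α,β-unsaturated carboxylic acid bound to ruthenium as its carboxylate; the ligand antipode fixes the face of hydrogen delivery to C-3 and sets the stereocentre that becomes C-3' of the target, and the homogeneous catalyst does not cleave the benzyl ether.

Step 10
Reactants: 14 (3S)-7-(benzyloxy)chroman-3-carboxylic acid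
Product: 15 [(3R)-7-(benzyloxy)chroman-3-yl]methanol
Conditions: BH3·SMe2, THF, 0 °C to rt; MeOH
Reagents that add atoms: none
Why: Borane reduction of the acid to the primary alcohol; no enolisable intermediate is formed, so the stereocentre is not at risk.

Step 11
Reactants: 15 [(3R)-7-(benzyloxy)chroman-3-yl]methanol; 16 (acetylmethylene)triphenylphosphorane
Product: 18 (E)-4-[(3R)-7-(benzyloxy)chroman-3-yl]but-3-en-2-one, via chroman-3-carbaldehyde 17 (not isolated)
Conditions: TEMPO (cat.), PhI(OAc)2, CH2Cl2, rt; then 16, 40 °C
Reagents that add atoms: none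
Why: The oxoammonium oxidation stops at aldehyde 17 under non-basic conditions and the ketone-stabilised ylide olefinates it in the same flask (Wittig reaction, E-selective), so the α-stereocentre of 17, which also has a β-aryloxy leaving group, is exposed neither to base nor to chromatography.

Step 12
Reactants: 9 methyl 2-[(3R,4S)-7-(benzyloxy)-3-ArB-chroman-4-yl]acetate; 18 (E)-4-[(3R)-7-(benzyloxy)chroman-3-yl]but-3-en-2-one
Product: 21 4-[(3R,4R)-7-(benzyloxy)-3-ArB-chroman-4-yl]-5-[(3R)-7-(benzyloxy)chroman-3-yl]cyclohexane-1,3-dione (epimers at ring carbons 4 and 5), via silyl ketene acetal 19 (not isolated), via keto ester 20 (not isolated)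
Conditions: LiN(i-Pr)2, THF, −78 °C, then TMSCl; solvent change to CH2Cl2; 18, TiCl4 (1.1 equiv), −78 °C; then KOtBu (8 equiv) in THF, −78 °C to rt; aq. HCl
Reagents that add atoms: chlorotrimethylsilane, C[Si](C)(C)Cl (its silyl group is present in 19 only and is lost before 21)
Why: The lithium enolate of 9 is trapped on oxygen as ketene acetal 19; TiCl4 activates 18 at its carbonyl and 19 adds to the β-carbon through an open transition state (Mukaiyama–Michael addition), forming D-1–D-6 and leaving the titanium enolate of keto ester 20. tert-Butoxide first converts the titanium chlorides into Ti(OtBu)4 and then equilibrates the enolates of 20; the methyl ketone enolate attacks the ester carbonyl in a Claisen condensation (6-(enolendo)-exo-trig closure of ring D), forming D-2–D-3, and loss of methoxide followed by deprotonation of the 1,3-dione makes the closure irreversible. The closest known reaction types are the Lewis-acid conjugate addition of ester silyl ketene acetals to enones and the Michael–Claisen synthesis of 5-substituted cyclohexane-1,3-diones used for 5-alkylresorcinols. D-1 and D-6 become stereocentres without control and need none, since both are flattened in step 13. The step needs 1,4- and not 1,2-addition, which the soft silyl nucleophile and the titanium-bound enone should secure, and it needs the right placement of the ring D oxygens, which is fixed because the only other Claisen mode would close a four-membered ring. Under the Lewis acid no dienolate of 18 forms (a dienolate would epimerise C-3' and expel O-1' by β-elimination), and in 20 and 21 none of C-3, C-4 and C-3' is α to a carbonyl group, so the three existing stereocentres should pass unchanged.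

Step 13
Reactants: 21 4-[(3R,4R)-7-(benzyloxy)-3-ArB-chroman-4-yl]-5-[(3R)-7-(benzyloxy)chroman-3-yl]cyclohexane-1,3-dione
Product: 23 4-[(3R,4S)-7-(benzyloxy)-3-ArB-chroman-4-yl]-5-[(3R)-7-(benzyloxy)chroman-3-yl]benzene-1,3-diol, via bis(trimethylsilyl) dienol ether 22 (not isolated)
Conditions: TMSOTf, Et3N, CH2Cl2, 0 °C; then Pd(OAc)2 (1.1 equiv), MeCN, rt; 1 M HCl, THF
Reagents that add atoms: trimethylsilyl trifluoromethanesulfonate, C[Si](C)(C)OS(=O)(=O)C(F)(F)F (its silyl groups are present in 22 only)
Why: Saegusa–Ito oxidation; double O-silylation gives dienol ether 22, divalent palladium adds to its D-5 terminus with loss of trimethylsilyl acetate, syn β-hydride elimination of the D-6 hydrogen gives a cross-conjugated dienone that tautomerises through the D-1 hydrogen to the arene, and the acid work-up removes the remaining silyl group. The conditions are neither acidic nor electrophilic towards the alkoxyarenes and should leave the benzyl ethers and the three stereocentres alone.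

Step 14
Reactants: 23 4-[(3R,4S)-7-(benzyloxy)-3-ArB-chroman-4-yl]-5-[(3R)-7-(benzyloxy)chroman-3-yl]benzene-1,3-diol
Product: 24 5-(benzyloxy)-2-[(3R,4S)-7-(benzyloxy)-3-ArB-chroman-4-yl]-3-[(3R)-7-(benzyloxy)chroman-3-yl]phenol (benzyl on the D-4 oxygen, D-2 hydroxyl free)
Conditions: BnBr (1.0 equiv), K2CO3, acetone, rt
Reagents that add atoms: benzyl bromide, BrCc1ccccc1
Why: Williamson etherification with one equivalent of electrophile; the D-4 hydroxyl lies between two ring hydrogens whereas the D-2 hydroxyl is ortho to the diarylmethine on D-1, so the exposed phenoxide should react first.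

Step 15
Reactants: 24 5-(benzyloxy)-2-[(3R,4S)-7-(benzyloxy)-3-ArB-chroman-4-yl]-3-[(3R)-7-(benzyloxy)chroman-3-yl]phenol
Product: 25 (3R,4S)-7-(benzyloxy)-4-{4-(benzyloxy)-2-[(3R)-7-(benzyloxy)chroman-3-yl]-6-methoxyphenyl}-3-ArB-chromane
Conditions: MeI, K2CO3, DMF, 50 °C
Reagents that add atoms: iodomethane, CI
Why: Williamson methylation of the only remaining hydroxyl; the small electrophile in warm DMF should overcome the hindrance at D-2.

Step 16
Reactants: 25 (3R,4S)-7-(benzyloxy)-4-{4-(benzyloxy)-2-[(3R)-7-(benzyloxy)chroman-3-yl]-6-methoxyphenyl}-3-ArB-chromane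
Product: 26 3-[(3R)-7-hydroxychroman-3-yl]-4-[(3R,4S)-7-hydroxy-3-(3-hydroxy-2,4-dimethoxyphenyl)chroman-4-yl]-5-methoxyphenol (CNP0305801.1)
Conditions: H2 (1 atm), Pd/C, EtOAc/MeOH, rt
Reagents that add atoms: none
Why: Hydrogenolysis of the four aryl benzyl ethers; the chroman C–O bonds are not benzylic at carbon and the methyl ethers are inert, so the target should be released with its three stereocentres unchanged.

## Compound list

1 | 7-hydroxychroman-4-one | O=C1CCOc2cc(O)ccc12 | starting material
2 | 7-(benzyloxy)chroman-4-one | O=C1CCOc2cc(OCc3ccccc3)ccc12 | intermediate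
3 | 2,6-dimethoxyphenol | COc1cccc(OC)c1O | starting material
4 | 2-(benzyloxy)-1,3-dimethoxybenzene | COc1cccc(OC)c1OCc1ccccc1 | intermediate
5 | 2-(benzyloxy)-4-bromo-1,3-dimethoxybenzene | COc1ccc(Br)c(OC)c1OCc1ccccc1 | intermediate
6 | rac-7-(benzyloxy)-3-ArB-chroman-4-one | COc1ccc(C2COc3cc(OCc4ccccc4)ccc3C2=O)c(OC)c1OCc1ccccc1 | intermediate
7 | (3R,4R)-7-(benzyloxy)-3-ArB-chroman-4-ol (cis) | COc1ccc([C@@H]2COc3cc(OCc4ccccc4)ccc3[C@@H]2O)c(OC)c1OCc1ccccc1 | intermediate
8 | tert-butyl[(1-methoxyethenyl)oxy]dimethylsilane | C=C(OC)O[Si](C)(C)C(C)(C)C | starting material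
9 | methyl 2-[(3R,4S)-7-(benzyloxy)-3-ArB-chroman-4-yl]acetate (trans) | COc1ccc([C@@H]2COc3cc(OCc4ccccc4)ccc3[C@H]2CC(=O)OC)c(OC)c1OCc1ccccc1 | intermediate
10 | 4-(benzyloxy)-2-hydroxybenzaldehyde | O=Cc1ccc(OCc2ccccc2)cc1O | starting material
11 | tert-butyl acrylate | C=CC(=O)OC(C)(C)C | starting material
12 | tert-butyl 7-(benzyloxy)-2H-chromene-3-carboxylate | CC(C)(C)OC(=O)C1=Cc2ccc(OCc3ccccc3)cc2OC1 | intermediate
13 | 7-(benzyloxy)-2H-chromene-3-carboxylic acid | OC(=O)C1=Cc2ccc(OCc3ccccc3)cc2OC1 | intermediate
14 | (3S)-7-(benzyloxy)chroman-3-carboxylic acid | OC(=O)[C@@H]1COc2cc(OCc3ccccc3)ccc2C1 | intermediate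
15 | [(3R)-7-(benzyloxy)chroman-3-yl]methanol | OC[C@@H]1COc2cc(OCc3ccccc3)ccc2C1 | intermediate
16 | (acetylmethylene)triphenylphosphorane | CC(=O)C=P(c1ccccc1)(c1ccccc1)c1ccccc1 | starting material
17 | (3S)-7-(benzyloxy)chroman-3-carbaldehyde | O=C[C@@H]1COc2cc(OCc3ccccc3)ccc2C1 | intermediate (formed in the flask, not isolated)
18 | (E)-4-[(3R)-7-(benzyloxy)chroman-3-yl]but-3-en-2-one | CC(=O)/C=C/[C@@H]1COc2cc(OCc3ccccc3)ccc2C1 | intermediate
19 | {[2-[(3R,4R)-7-(benzyloxy)-3-ArB-chroman-4-yl]-1-methoxyethenyl]oxy}trimethylsilane (enol ether geometry not defined) | COc1ccc([C@@H]2COc3cc(OCc4ccccc4)ccc3[C@H]2C=C(OC)O[Si](C)(C)C)c(OC)c1OCc1ccccc1 | intermediate (formed in the flask, not isolated)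
20 | methyl 2-[(3R,4R)-7-(benzyloxy)-3-ArB-chroman-4-yl]-3-[(3R)-7-(benzyloxy)chroman-3-yl]-5-oxohexanoate (C-2 and C-3 of the chain unassigned) | COc1ccc([C@@H]2COc3cc(OCc4ccccc4)ccc3[C@H]2C(C(=O)OC)C(CC(C)=O)[C@@H]2COc3cc(OCc4ccccc4)ccc3C2)c(OC)c1OCc1ccccc1 | intermediate (formed in the flask, not isolated)
21 | 4-[(3R,4R)-7-(benzyloxy)-3-ArB-chroman-4-yl]-5-[(3R)-7-(benzyloxy)chroman-3-yl]cyclohexane-1,3-dione (ring carbons 4 and 5 unassigned) | COc1ccc([C@@H]2COc3cc(OCc4ccccc4)ccc3[C@H]2C2C(=O)CC(=O)CC2[C@@H]2COc3cc(OCc4ccccc4)ccc3C2)c(OC)c1OCc1ccccc1 | intermediate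
22 | 1,3-bis(trimethylsilyloxy)cyclohexa-1,3-diene bearing the (3R)-7-(benzyloxy)chroman-3-yl group on C-5 and the (3R,4R)-7-(benzyloxy)-3-ArB-chroman-4-yl group on C-6 | COc1ccc([C@@H]2COc3cc(OCc4ccccc4)ccc3[C@H]2C2C(O[Si](C)(C)C)=CC(O[Si](C)(C)C)=CC2[C@@H]2COc3cc(OCc4ccccc4)ccc3C2)c(OC)c1OCc1ccccc1 | intermediate (formed in the flask, not isolated)
23 | 4-[(3R,4S)-7-(benzyloxy)-3-ArB-chroman-4-yl]-5-[(3R)-7-(benzyloxy)chroman-3-yl]benzene-1,3-diol | COc1ccc([C@@H]2COc3cc(OCc4ccccc4)ccc3[C@H]2c2c(O)cc(O)cc2[C@@H]2COc3cc(OCc4ccccc4)ccc3C2)c(OC)c1OCc1ccccc1 | intermediate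
24 | 5-(benzyloxy)-2-[(3R,4S)-7-(benzyloxy)-3-ArB-chroman-4-yl]-3-[(3R)-7-(benzyloxy)chroman-3-yl]phenol | COc1ccc([C@@H]2COc3cc(OCc4ccccc4)ccc3[C@H]2c2c(O)cc(OCc3ccccc3)cc2[C@@H]2COc3cc(OCc4ccccc4)ccc3C2)c(OC)c1OCc1ccccc1 | intermediate
25 | (3R,4S)-7-(benzyloxy)-4-{4-(benzyloxy)-2-[(3R)-7-(benzyloxy)chroman-3-yl]-6-methoxyphenyl}-3-ArB-chromane | COc1ccc([C@@H]2COc3cc(OCc4ccccc4)ccc3[C@H]2c2c(OC)cc(OCc3ccccc3)cc2[C@@H]2COc3cc(OCc4ccccc4)ccc3C2)c(OC)c1OCc1ccccc1 | intermediate
26 | 3-[(3R)-7-hydroxychroman-3-yl]-4-[(3R,4S)-7-hydroxy-3-(3-hydroxy-2,4-dimethoxyphenyl)chroman-4-yl]-5-methoxyphenol | COc1ccc([C@@H]2COc3cc(O)ccc3[C@H]2c2c(OC)cc(O)cc2[C@@H]2COc3cc(O)ccc3C2)c(OC)c1O | target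

## Step count and least certain steps

Total step count: 16. Longest linear sequence: 10 steps (steps 2–6 and 12–16 from 3; the lower arm from 10, steps 7–16, is equally long).

**Step 12 (key step).** The conjugate addition joins two carbons that each carry a branched chroman substituent. It may be so slow that ketene acetal 19 is lost to hydrolysis or 1,2-addition. Once the alkoxide is added, the Michael addition may also revert before the Claisen condensation closes, and the freed enone would then be destroyed by γ-deprotonation. Fallback, from 9 and 18 back to 21: the order of the two bond formations is reversed so that the hindered bond forms intramolecularly. Ester 9 is saponified (LiOH, THF/water) to 2-[(3R,4S)-7-(benzyloxy)-3-ArB-chroman-4-yl]acetic acid F1. F1 is converted (1H-benzotriazole, EDC·HCl, CH2Cl2) into the N-acylbenzotriazole F2. Soft enolisation of 18 at its methyl group (MgBr2·OEt2, i-Pr2NEt, CH2Cl2) and C-acylation by F2 forms D-2–D-3 first and gives the unsaturated 1,3-diketone F3. The terminal enolate of F3 then closes D-1–D-6 by a 6-endo-trig Michael addition (KOtBu, THF, 0 °C) to give 21.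

**Step 13.** The double silylation may stay incomplete at the hindered D-2 carbonyl, or the palladium-mediated oxidation may stop at the enone level and give mixtures. Fallback, from 21 back to 23: selenoxide elimination. The dianion of 21 (LiN(i-Pr)2, 2.2 equiv, THF, −78 °C) is selenenylated with PhSeCl at the D-5 methylene to give the 6-(phenylselanyl) dione F4. H2O2 oxidises F4 to the selenoxide F5, which undergoes syn-elimination towards D-6 at room temperature, and the resulting ene-dione tautomerises to 23.

**Step 6.** The C-4 cation may lose the C-3 proton, an elimination to the isoflav-3-ene that destroys C-3. The ketene acetal may also be consumed by silyl transfer to the hydroxyl, and the trans selectivity may be eroded. Fallback, from 7 back to 9: Hosomi–Sakurai allylation (allyltrimethylsilane, BF3·OEt2, CH2Cl2, −78 °C) with a non-basic π-nucleophile should give the trans 4-allyl isoflavan F6. Lemieux–Johnson cleavage (OsO4 cat., NaIO4, 2,6-lutidine, dioxane/water) gives the aldehyde F7. Pinnick oxidation (NaClO2, NaH2PO4, 2-methyl-2-butene) gives the acid F1 already described for step 12, and methylation (MeI, K2CO3, DMF) gives 9.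

**Step 14.** Discrimination between the two ring D hydroxyls may be insufficient, with benzylation at D-2 and double benzylation competing. Fallback, from 23 back to 26: a much bulkier electrophile is used for the differentiation. Triisopropylsilyl chloride and imidazole (DMF, 0 °C) silylate the D-4 hydroxyl to give the silyl ether F8. The D-2 hydroxyl is methylated (MeI, K2CO3, acetone) to give F9. Bu4NF (THF) removes the silyl group to give the D-4 phenol F10, and hydrogenolysis (H2, Pd/C) of its three benzyl ethers gives 26.

**Step 4.** The chromanone enolate may open by β-elimination of the phenoxide, and oxidative addition of the electron-rich, ortho-substituted bromide may be slow. Fallback, from 2 and 5 back to 7: a Suzuki–Miyaura route through the isoflavone. Chromanone 2 is brominated twice at C-3 (CuBr2, EtOAc/CHCl3, reflux) to the 3,3-dibromide F11 and dehydrobrominated (Et3N) to the 3-bromochromone F12. Bromide 5 is converted (n-BuLi, THF, −78 °C; B(Oi-Pr)3; aq. HCl) into the boronic acid F13. Coupling (Pd(PPh3)4, K2CO3, dioxane/water, 80 °C) gives the isoflavone F14. Asymmetric transfer hydrogenation with the catalyst of step 5 then reduces the C=C and C=O bonds in turn, passing through 6, to give 7.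

**Step 11.** Aldehyde 17 may epimerise at C-3 or lose the ring oxygen by β-elimination while the ketone-stabilised ylide reacts slowly. Fallback, from 15 back to 18: an aldol reaction replaces the Wittig reaction. Crude 17 from the same oxidation is treated at −78 °C with 2-(trimethylsilyloxy)propene and BF3·OEt2 (Mukaiyama aldol reaction) to give the β-hydroxy ketone F15, which is dehydrated with catalytic TsOH in toluene at 50 °C to 18.

## Further compounds

F1 | step 12 | 2-[(3R,4S)-7-(benzyloxy)-3-ArB-chroman-4-yl]acetic acid | COc1ccc([C@@H]2COc3cc(OCc4ccccc4)ccc3[C@H]2CC(=O)O)c(OC)c1OCc1ccccc1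
F2 | step 12 | 1-(1H-benzotriazol-1-yl)-2-[(3R,4S)-7-(benzyloxy)-3-ArB-chroman-4-yl]ethan-1-one | COc1ccc([C@@H]2COc3cc(OCc4ccccc4)ccc3[C@H]2CC(=O)n2nnc3ccccc32)c(OC)c1OCc1ccccc1
F3 | step 12 | (5E)-1-[(3R,4S)-7-(benzyloxy)-3-ArB-chroman-4-yl]-6-[(3R)-7-(benzyloxy)chroman-3-yl]hex-5-ene-2,4-dione | COc1ccc([C@@H]2COc3cc(OCc4ccccc4)ccc3[C@H]2CC(=O)CC(=O)/C=C/[C@@H]2COc3cc(OCc4ccccc4)ccc3C2)c(OC)c1OCc1ccccc1
F4 | step 13 | 4-[(3R,4R)-7-(benzyloxy)-3-ArB-chroman-4-yl]-5-[(3R)-7-(benzyloxy)chroman-3-yl]-6-(phenylselanyl)cyclohexane-1,3-dione | COc1ccc([C@@H]2COc3cc(OCc4ccccc4)ccc3[C@H]2C2C(=O)CC(=O)C([Se]c3ccccc3)C2[C@@H]2COc3cc(OCc4ccccc4)ccc3C2)c(OC)c1OCc1ccccc1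
F5 | step 13 | 6-(benzeneseleninyl)-4-[(3R,4R)-7-(benzyloxy)-3-ArB-chroman-4-yl]-5-[(3R)-7-(benzyloxy)chroman-3-yl]cyclohexane-1,3-dione | COc1ccc([C@@H]2COc3cc(OCc4ccccc4)ccc3[C@H]2C2C(=O)CC(=O)C([Se](=O)c3ccccc3)C2[C@@H]2COc3cc(OCc4ccccc4)ccc3C2)c(OC)c1OCc1ccccc1
F6 | step 6 | (3R,4S)-7-(benzyloxy)-3-ArB-4-(prop-2-en-1-yl)chromane | COc1ccc([C@@H]2COc3cc(OCc4ccccc4)ccc3[C@H]2CC=C)c(OC)c1OCc1ccccc1
F7 | step 6 | 2-[(3R,4S)-7-(benzyloxy)-3-ArB-chroman-4-yl]acetaldehyde | COc1ccc([C@@H]2COc3cc(OCc4ccccc4)ccc3[C@H]2CC=O)c(OC)c1OCc1ccccc1
F8 | step 14 | 2-[(3R,4S)-7-(benzyloxy)-3-ArB-chroman-4-yl]-3-[(3R)-7-(benzyloxy)chroman-3-yl]-5-[(triisopropylsilyl)oxy]phenol | COc1ccc([C@@H]2COc3cc(OCc4ccccc4)ccc3[C@H]2c2c(O)cc(O[Si](C(C)C)(C(C)C)C(C)C)cc2[C@@H]2COc3cc(OCc4ccccc4)ccc3C2)c(OC)c1OCc1ccccc1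
F9 | step 14 | (3R,4S)-7-(benzyloxy)-4-{2-[(3R)-7-(benzyloxy)chroman-3-yl]-6-methoxy-4-[(triisopropylsilyl)oxy]phenyl}-3-ArB-chromane | COc1ccc([C@@H]2COc3cc(OCc4ccccc4)ccc3[C@H]2c2c(OC)cc(O[Si](C(C)C)(C(C)C)C(C)C)cc2[C@@H]2COc3cc(OCc4ccccc4)ccc3C2)c(OC)c1OCc1ccccc1
F10 | step 14 | 4-[(3R,4S)-7-(benzyloxy)-3-ArB-chroman-4-yl]-3-[(3R)-7-(benzyloxy)chroman-3-yl]-5-methoxyphenol | COc1ccc([C@@H]2COc3cc(OCc4ccccc4)ccc3[C@H]2c2c(OC)cc(O)cc2[C@@H]2COc3cc(OCc4ccccc4)ccc3C2)c(OC)c1OCc1ccccc1
F11 | step 4 | 7-(benzyloxy)-3,3-dibromochroman-4-one | O=C1c2ccc(OCc3ccccc3)cc2OCC1(Br)Br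
F12 | step 4 | 7-(benzyloxy)-3-bromo-4H-chromen-4-one | O=c1c(Br)coc2cc(OCc3ccccc3)ccc12
F13 | step 4 | [3-(benzyloxy)-2,4-dimethoxyphenyl]boronic acid | COc1ccc(B(O)O)c(OC)c1OCc1ccccc1
F14 | step 4 | 7-(benzyloxy)-3-ArB-4H-chromen-4-one | COc1ccc(-c2coc3cc(OCc4ccccc4)ccc3c2=O)c(OC)c1OCc1ccccc1
F15 | step 11 | 4-[(3S)-7-(benzyloxy)chroman-3-yl]-4-hydroxybutan-2-one (carbinol carbon unassigned) | CC(=O)CC(O)[C@@H]1COc2cc(OCc3ccccc3)ccc2C1
A1 | alternative 1 | 5-(benzyloxy)-3-methoxy-2-(trimethylsilyl)phenyl trifluoromethanesulfonate | COc1cc(OCc2ccccc2)cc(OS(=O)(=O)C(F)(F)F)c1[Si](C)(C)C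
A2 | alternative 1 | methyl 3-[2,4-bis(benzyloxy)phenyl]-3-oxopropanoate | COC(=O)CC(=O)c1ccc(OCc2ccccc2)cc1OCc1ccccc1
A3 | alternative 1 | methyl 2-[5-(benzyloxy)-2-[2,4-bis(benzyloxy)benzoyl]-3-methoxyphenyl]acetate | COC(=O)Cc1cc(OCc2ccccc2)cc(OC)c1C(=O)c1ccc(OCc2ccccc2)cc1OCc1ccccc1
A4 | alternative 2 | 2-{5-(benzyloxy)-2-[(3R,4S)-7-(benzyloxy)-3-ArB-chroman-4-yl]-3-methoxyphenyl}-4,4,5,5-tetramethyl-1,3,2-dioxaborolane | COc1ccc([C@@H]2COc3cc(OCc4ccccc4)ccc3[C@H]2c2c(OC)cc(OCc3ccccc3)cc2B2OC(C)(C)C(C)(C)O2)c(OC)c1OCc1ccccc1
A5 | alternative 2 | vinyllithium | [Li]C=C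
A6 | alternative 2 | 4-(benzyloxy)-2-(methoxymethoxy)phenyl trifluoromethanesulfonate | COCOc1cc(OCc2ccccc2)ccc1OS(=O)(=O)C(F)(F)F
A7 | alternative 2 | pinacol boronic ester of the secondary carbon (future C-3') carrying ring D of the upper unit and the 4-(benzyloxy)-2-(methoxymethoxy)benzyl group | COc1ccc([C@@H]2COc3cc(OCc4ccccc4)ccc3[C@H]2c2c(OC)cc(OCc3ccccc3)cc2[C@@H](Cc2ccc(OCc3ccccc3)cc2OCOC)B2OC(C)(C)C(C)(C)O2)c(OC)c1OCc1ccccc1
A8 | alternative 3 | 6-(benzyloxy)-8-methoxy-1H-isochromene-1,3(4H)-dione | COc1cc(OCc2ccccc2)cc2c1C(=O)OC(=O)C2
A9 | alternative 3 | 4-(benzyloxy)-2-(methoxymethoxy)benzaldehyde | COCOc1cc(OCc2ccccc2)ccc1C=O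
A10 | alternative 3 | trans-6-(benzyloxy)-3-[4-(benzyloxy)-2-(methoxymethoxy)phenyl]-8-methoxy-1-oxoisochromane-4-carboxylic acid | COc1cc(OCc2ccccc2)cc2c1C(=O)O[C@H](c1ccc(OCc3ccccc3)cc1OCOC)[C@H]2C(=O)O
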